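**Retrosynthetic overview**
1. Myrrhanone B ⇐ C11–C12 bond: a C11 phenyl sulfone on the bicyclic core is alkylated with a farnesol-derived C12 allylic bromide (C26 carried as a silyl-protected allylic alcohol); desulfonylation, then late oxidation to the C3 ketone and the C26 acid.
2. C8 and C9 of ring B ⇐ 8-oxo-9-methylene decalin: methylcerium addition to C8 (8α-OH), then a C9=C11 vinyl sulfone whose hydrogenation is directed by the 8α-hydroxyl (9α-H).
3. Feature and key disconnection: the congested C4–C5 bond of ring A, which joins the gem-dimethyl carbon C4 (next to the C3 ketone) to the ring-fusion carbon C5 whose hydrogen is cis to the C10 methyl; it is cut to a tertiary α-keto radical at C4, tethered from quaternary C10, adding 6-exo to a C5=C6 alkene.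
4. Radical precursor ⇐ 2-methylcyclohexane-1,3-dione: allylation, yeast desymmetrisation (sets C10), ketalisation, dehydration, chain extension to the α-bromo isopropyl ketone.
5. Ring order: ring B is the carbocycle of the dione and is present from step 1; ring A is closed in step 10.

Key step: step 10

Remark: the target SMILES places H-5 and the C10 methyl on the same face (cis-fused decalin); the route is aimed at exactly this isomer.
Remark: polypodane numbering is used (decalin C1–C10, C11 on C9, C26 the terminal oxidised carbon); β is the face of the C10 methyl. The C3 carbinol (16–37) and the centres left open in 11, 21, 25, 26 (alkene geometry) and 35 are temporary and are erased later.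

Step 1
Reactants: 1 2-methylcyclohexane-1,3-dione; 2 allyl bromide
Product: 3 2-methyl-2-(prop-2-enyl)cyclohexane-1,3-dione
Conditions: NaOH (1 M aq), Bu4NI (cat.), rt
Reagents that add atoms: none
Why: C-alkylation of the stabilised dione enolate with an allylic halide in water should give the 2,2-disubstituted dione, with no stereocentre formed.

Step 2
Reactants: 3 2-methyl-2-(prop-2-enyl)cyclohexane-1,3-dione
Product: 4 (2S,3S)-3-hydroxy-2-methyl-2-(prop-2-enyl)cyclohexan-1-one
Conditions: baker's yeast (Saccharomyces cerevisiae), sucrose, H2O, 30 °C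
Reagents that add atoms: none
Why: Microbial desymmetrisation (enantiotopic-group-selective ketone reduction) of the prochiral 2,2-disubstituted 1,3-dione should reduce one carbonyl only, which fixes the quaternary carbon (future C10) as S; the carbinol centre is removed in step 4.

Step 3
Reactants: 4 (2S,3S)-3-hydroxy-2-methyl-2-(prop-2-enyl)cyclohexan-1-one
Product: 5 (6S,7S)-6-methyl-6-(prop-2-enyl)-1,4-dioxaspiro[4.5]decan-7-ol
Conditions: HOCH2CH2OH, p-TsOH (cat.), benzene, reflux, Dean–Stark
Reagents that add atoms: ethylene glycol, OCCO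
Why: Acid-catalysed dioxolane formation should mask the remaining ketone (future C9) and leave both stereocentres untouched.

Step 4
Reactants: 5 (6S,7S)-6-methyl-6-(prop-2-enyl)-1,4-dioxaspiro[4.5]decan-7-ol
Product: 7 (6S)-6-methyl-6-(prop-2-enyl)-1,4-dioxaspiro[4.5]dec-7-ene, via secondary mesylate 6 (not isolated)
Conditions: MsCl, Et3N, CH2Cl2, 0 °C; then KOtBu, DMSO, 20 °C, short time
Reagents that add atoms: none
Why: Sulfonylation followed by E2 elimination should give the ring alkene (future C5=C6), because the neopentyl mesylate cannot be substituted and only the ring CH2 offers an anti hydrogen; the brief exposure at 20 °C should leave the unactivated allyl group in place.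

Step 5
Reactants: 7 (6S)-6-methyl-6-(prop-2-enyl)-1,4-dioxaspiro[4.5]dec-7-ene
Product: 8 3-[(6S)-6-methyl-1,4-dioxaspiro[4.5]dec-7-en-6-yl]propan-1-ol
Conditions: 9-BBN, THF, 0 °C to rt; then NaOH, H2O2, 0 °C
Reagents that add atoms: hydrogen peroxide, OO
Why: Anti-Markovnikov hydroboration–oxidation with the bulky borane should take the terminal alkene only and spare the ring alkene that flanks the quaternary carbon.

Step 6
Reactants: 8 3-[(6S)-6-methyl-1,4-dioxaspiro[4.5]dec-7-en-6-yl]propan-1-ol
Product: 9 3-[(6S)-6-methyl-1,4-dioxaspiro[4.5]dec-7-en-6-yl]propanal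
Conditions: Dess–Martin periodinane, NaHCO3, CH2Cl2, rt
Reagents that add atoms: none
Why: Buffered Dess–Martin oxidation should stop at the aldehyde (future C3) and keep the ketal.

Step 7
Reactants: 9 3-[(6S)-6-methyl-1,4-dioxaspiro[4.5]dec-7-en-6-yl]propanal; 10 isopropenylmagnesium bromide
Product: 11 2-methyl-5-[(6S)-6-methyl-1,4-dioxaspiro[4.5]dec-7-en-6-yl]pent-1-en-3-ol (both carbinol epimers)
Conditions: THF, −78 °C to 0 °C; NH4Cl (aq)
Reagents that add atoms: none
Why: Grignard addition to the aldehyde should deliver the future C4 with its two methyl carbons; the carbinol forms unselectively and is oxidised in step 8.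

Step 8
Reactants: 11 2-methyl-5-[(6S)-6-methyl-1,4-dioxaspiro[4.5]dec-7-en-6-yl]pent-1-en-3-ol
Product: 12 2-methyl-5-[(6S)-6-methyl-1,4-dioxaspiro[4.5]dec-7-en-6-yl]pent-1-en-3-one
Conditions: Dess–Martin periodinane, NaHCO3, CH2Cl2, 0 °C
Reagents that add atoms: none
Why: Dess–Martin oxidation of the allylic alcohol should give the isopropenyl ketone without touching ketal or ring alkene.

Step 9
Reactants: 12 2-methyl-5-[(6S)-6-methyl-1,4-dioxaspiro[4.5]dec-7-en-6-yl]pent-1-en-3-one
Product: 14 2-bromo-2-methyl-5-[(6S)-6-methyl-1,4-dioxaspiro[4.5]dec-7-en-6-yl]pentan-3-one, via triethylsilyl enol ether 13 (not isolated)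
Conditions: Et3SiH, RhCl(PPh3)3 (cat.), THF, 50 °C; then NBS, THF, −78 °C to 0 °C
Reagents that add atoms: N-bromosuccinimide, O=C1CCC(=O)N1Br
Why: Rhodium-catalysed 1,4-hydrosilylation of the enone should place the enol silane regiospecifically on the isopropyl carbon, and electrophilic bromination of that silyl enol ether should put bromine only on the tertiary α-carbon (C4), which direct bromination of the isopropyl ketone could not guarantee.

Step 10
Reactants: 14 2-bromo-2-methyl-5-[(6S)-6-methyl-1,4-dioxaspiro[4.5]dec-7-en-6-yl]pentan-3-one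
Product: 15 cis-4,4,10-trimethyldecalin-3,9-dione 9-ethylene ketal (5β-H, 10β-CH3)
Conditions: Bu3SnH (syringe pump), AIBN (cat.), benzene, 80 °C, 0.01 M
Reagents that add atoms: none
Why: The tributyltin radical abstracts bromine from 14 to give the electrophilic tertiary α-keto radical at C4, which adds to C5 of the electron-rich ring alkene through an early transition state that tolerates the neighbouring quaternary C10; the secondary C6 radical then takes hydrogen from Bu3SnH and carries the chain. The closest known reaction type is the tin-hydride-mediated cyclisation of α-keto radicals from α-bromo ketones onto cycloalkenes. Ring A closes in the 6-exo-trig mode (C4–C3–C2–C1–C10–C5). The new stereocentre C5 is set by the tether: the three-atom chain anchored at C10 reaches C5 only on the face that carries the C10–C1 bond, so H-5 ends cis to the C10 methyl. The step needs exo over endo closure and cyclisation over direct reduction; attack at C6 would give a strained bridged ring, and slow hydride addition at high dilution keeps premature reduction down.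

Step 11
Reactants: 15 cis-4,4,10-trimethyldecalin-3,9-dione 9-ethylene ketal
Product: 17 3α-hydroxy-4,4,10-trimethyl-cis-decalin-9-one, via 3α-hydroxy ketal 16 (not isolated)
Conditions: NaBH4, MeOH, 0 °C; then HCl (1 M aq), THF, rt
Reagents that add atoms: water, O
Why: Borohydride reduction should deliver hydride to C3 from the convex β face (3α-alcohol, a temporary centre), and acid hydrolysis of the dioxolane then frees the C9 ketone, so the two carbonyls are differentiated.

Step 12
Reactants: 17 3α-hydroxy-4,4,10-trimethyl-cis-decalin-9-one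
Product: 18 3α-(tert-butyldimethylsilyloxy)-4,4,10-trimethyl-cis-decalin-9-one
Conditions: TBSOTf, 2,6-lutidine, CH2Cl2, 0 °C
Reagents that add atoms: tert-butyldimethylsilyl triflate, CC(C)(C)[Si](C)(C)OS(=O)(=O)C(F)(F)F
Why: Silylation with the silyl triflate should protect the hindered neopentyl carbinol with retention, and the ketone is not enolised by lutidine at this temperature.

Step 13
Reactants: 18 3α-(tert-butyldimethylsilyloxy)-4,4,10-trimethyl-cis-decalin-9-one; 19 methyltriphenylphosphonium bromide
Product: 20 3α-(tert-butyldimethylsilyloxy)-4,4,10-trimethyl-9-methylene-cis-decalin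
Conditions: KOtBu, toluene, 90 °C
Reagents that add atoms: none
Why: Wittig methylenation should work on a ketone hindered on one side only and installs C11.

Step 14
Reactants: 20 3α-(tert-butyldimethylsilyloxy)-4,4,10-trimethyl-9-methylene-cis-decalin
Product: 22 3α-(tert-butyldimethylsilyloxy)-4,4,10-trimethyl-9-methylene-cis-decalin-8-one, via C8 allylic alcohol 21 (not isolated)
Conditions: SeO2 (cat.), t-BuOOH, CH2Cl2, rt; then Dess–Martin periodinane, NaHCO3, CH2Cl2, rt
Reagents that add atoms: tert-butyl hydroperoxide, CC(C)(C)OO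
Why: Selenium dioxide allylic hydroxylation (ene reaction, then [2,3]-sigmatropic shift) can only occur at C8 because C10 is quaternary, and oxidation of the carbinol gives the exocyclic enone, so the configuration of 21 does not matter.

Step 15
Reactants: 22 3α-(tert-butyldimethylsilyloxy)-4,4,10-trimethyl-9-methylene-cis-decalin-8-one; 23 methyllithium
Product: 24 3α-(tert-butyldimethylsilyloxy)-4,4,8β,10-tetramethyl-9-methylene-cis-decalin-8α-ol
Conditions: CeCl3, THF, −78 °C
Reagents that add atoms: none
Why: 1,2-Addition of the organocerium reagent to the enone carbonyl should bring methyl to C8 by equatorial attack on the β face, because in the chair that keeps both C4 methyls out of the concave face the C10–C1 bond is axial and blocks the α face 1,3 to C8; this sets 8β-CH3 and 8α-OH.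

Step 16
Reactants: 24 3α-(tert-butyldimethylsilyloxy)-4,4,8β,10-tetramethyl-9-methylene-cis-decalin-8α-ol
Product: 26 3α-(tert-butyldimethylsilyloxy)-4,4,8β,10-tetramethyl-9-(phenylsulfonylmethylene)-cis-decalin-8α-ol, via tertiary β-iodo sulfone 25 (not isolated)
Conditions: PhSO2Na, I2, EtOAc–H2O, rt; then DBU, CH2Cl2, 0 °C to rt
Reagents that add atoms: sodium benzenesulfinate, [Na+].[O-]S(=O)c1ccccc1
Why: Radical iodosulfonylation should put the sulfonyl group on the terminal C11 and iodine on C9, and dehydroiodination can only give the vinyl sulfone because C8 and C10 carry no hydrogen; the alkene geometry is irrelevant.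

Step 17
Reactants: 26 3α-(tert-butyldimethylsilyloxy)-4,4,8β,10-tetramethyl-9-(phenylsulfonylmethylene)-cis-decalin-8α-ol
Product: 27 3α-(tert-butyldimethylsilyloxy)-4,4,8β,10-tetramethyl-9β-(phenylsulfonylmethyl)-cis-decalin-8α-ol
Conditions: H2 (1 atm), [Ir(cod)(PCy3)(py)]PF6 (cat.), CH2Cl2, rt
Reagents that add atoms: none
Why: Hydroxyl-directed homogeneous hydrogenation should deliver both hydrogens from the iridium bound to the axial 8α-hydroxyl to the α face of C9=C11, so H-9 is cis to the hydroxyl and C11 ends β.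

Step 18
Reactants: 28 (2E,6E)-farnesol
Product: 29 (2E,6E)-farnesyl acetate
Conditions: Ac2O, pyridine, DMAP (cat.), CH2Cl2, rt
Reagents that add atoms: acetic anhydride, CC(=O)OC(C)=O
Why: Acetylation protects C1-OH and deactivates the proximal alkene toward the allylic oxidation that follows.

Step 19
Reactants: 29 (2E,6E)-farnesyl acetate
Product: 30 (2E,6E,10E)-12-hydroxy-3,7,11-trimethyldodeca-2,6,10-trienyl acetate
Conditions: SeO2 (cat.), t-BuOOH, salicylic acid (cat.), CH2Cl2, rt
Reagents that add atoms: tert-butyl hydroperoxide, CC(C)(C)OO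
Why: Selenium dioxide allylic oxidation should select the (E)-methyl of the terminal, most electron-rich trisubstituted alkene and give the E allylic alcohol that becomes C26.

Step 20
Reactants: 30 (2E,6E,10E)-12-hydroxy-3,7,11-trimethyldodeca-2,6,10-trienyl acetate
Product: 31 (2E,6E,10E)-12-(tert-butyldimethylsilyloxy)-3,7,11-trimethyldodeca-2,6,10-trienyl acetate
Conditions: TBSCl, imidazole, CH2Cl2, rt
Reagents that add atoms: tert-butyldimethylsilyl chloride, CC(C)(C)[Si](C)(C)Cl
Why: Standard silylation of the primary allylic alcohol.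

Step 21
Reactants: 31 (2E,6E,10E)-12-(tert-butyldimethylsilyloxy)-3,7,11-trimethyldodeca-2,6,10-trienyl acetate
Product: 32 (2E,6E,10E)-12-(tert-butyldimethylsilyloxy)-3,7,11-trimethyldodeca-2,6,10-trien-1-ol
Conditions: K2CO3, MeOH, rt
Reagents that add atoms: none
Why: Methanolysis should remove the acetate and keep the silyl ether.

Step 22
Reactants: 32 (2E,6E,10E)-12-(tert-butyldimethylsilyloxy)-3,7,11-trimethyldodeca-2,6,10-trien-1-ol
Product: 34 tert-butyl{[(2E,6E,10E)-12-bromo-2,6,10-trimethyldodeca-2,6,10-trienyl]oxy}dimethylsilane, via allylic mesylate 33 (not isolated)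
Conditions: MsCl, Et3N, THF, −40 °C; then LiBr, THF, 0 °C
Reagents that add atoms: lithium bromide, [Li+].[Br-]
Why: Mesylation and SN2 bromide displacement under non-acidic conditions should give the primary allylic bromide without allylic transposition or loss of alkene geometry.

Step 23
Reactants: 27 3α-(tert-butyldimethylsilyloxy)-4,4,8β,10-tetramethyl-9β-(phenylsulfonylmethyl)-cis-decalin-8α-ol; 34 tert-butyl{[(2E,6E,10E)-12-bromo-2,6,10-trimethyldodeca-2,6,10-trienyl]oxy}dimethylsilane
Product: 35 3-O,26-O-bis(tert-butyldimethylsilyl)-11-(phenylsulfonyl) coupling product (C11 epimers)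
Conditions: n-BuLi (2.2 equiv), THF–HMPA, −78 °C; then 34, −78 °C to −20 °C
Reagents that add atoms: none
Why: Alkylation of the α-sulfonyl carbanion (as the alkoxide–carbanion dianion) with the primary allylic bromide by SN2 should form the C11–C12 bond; the C11 centre is erased in step 24.

Step 24
Reactants: 35 3-O,26-O-bis(tert-butyldimethylsilyl)-11-(phenylsulfonyl) coupling product
Product: 36 (13E,17E,21E)-3α,26-bis(tert-butyldimethylsilyloxy)-5β-polypoda-13,17,21-trien-8α-ol
Conditions: Na(Hg), Na2HPO4, MeOH–THF, −20 °C to 0 °C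
Reagents that add atoms: none
Why: Reductive desulfonylation by electron transfer should cleave the C11–S bond; the sulfone is not allylic, so no alkene can migrate.

Step 25
Reactants: 36 (13E,17E,21E)-3α,26-bis(tert-butyldimethylsilyloxy)-5β-polypoda-13,17,21-trien-8α-ol
Product: 37 (13E,17E,21E)-5β-polypoda-13,17,21-triene-3α,8α,26-triol
Conditions: Bu4NF, THF, 50 °C
Reagents that add atoms: none
Why: Fluoride desilylation should free both the hindered C3 carbinol and the allylic C26 alcohol.

Step 26
Reactants: 37 (13E,17E,21E)-5β-polypoda-13,17,21-triene-3α,8α,26-triol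
Product: 38 (13E,17E,21E)-8α-hydroxy-3-oxo-5β-polypoda-13,17,21-trien-26-al
Conditions: Dess–Martin periodinane, NaHCO3, CH2Cl2, rt
Reagents that add atoms: none
Why: Dess–Martin oxidation should convert the secondary C3 carbinol to the ketone (removing the temporary centre) and the allylic alcohol to the enal, while the tertiary C8 alcohol cannot react.

Step 27
Reactants: 38 (13E,17E,21E)-8α-hydroxy-3-oxo-5β-polypoda-13,17,21-trien-26-al
Product: 39 Myrrhanone B
Conditions: NaClO2, NaH2PO4, 2-methyl-2-butene, t-BuOH–H2O, rt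
Reagents that add atoms: sodium chlorite, [Na+].[O-]Cl=O
Why: Pinnick oxidation should take the enal to the acid with the E geometry kept; the alkene scavenger protects the trisubstituted double bonds.

**Compound list**
1 | 2-methylcyclohexane-1,3-dione | CC1C(=O)CCCC1=O | starting material
2 | allyl bromide | C=CCBr | starting material
3 | 2-methyl-2-(prop-2-enyl)cyclohexane-1,3-dione | C=CCC1(C)C(=O)CCCC1=O | intermediate
4 | (2S,3S)-3-hydroxy-2-methyl-2-(prop-2-enyl)cyclohexan-1-one | C=CC[C@@]1(C)[C@@H](O)CCCC1=O | intermediate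
5 | (6S,7S)-6-methyl-6-(prop-2-enyl)-1,4-dioxaspiro[4.5]decan-7-ol | C=CC[C@@]1(C)[C@@H](O)CCCC12OCCO2 | intermediate
6 | (6S,7S)-6-methyl-6-(prop-2-enyl)-1,4-dioxaspiro[4.5]decan-7-yl methanesulfonate | C=CC[C@@]1(C)[C@@H](OS(C)(=O)=O)CCCC12OCCO2 | intermediate (not isolated)
7 | (6S)-6-methyl-6-(prop-2-enyl)-1,4-dioxaspiro[4.5]dec-7-ene | C=CC[C@@]1(C)C=CCCC12OCCO2 | intermediate
8 | 3-[(6S)-6-methyl-1,4-dioxaspiro[4.5]dec-7-en-6-yl]propan-1-ol | OCCC[C@@]1(C)C=CCCC12OCCO2 | intermediate
9 | 3-[(6S)-6-methyl-1,4-dioxaspiro[4.5]dec-7-en-6-yl]propanal | O=CCC[C@@]1(C)C=CCCC12OCCO2 | intermediate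
10 | isopropenylmagnesium bromide | C=C(C)[Mg]Br | starting material
11 | 2-methyl-5-[(6S)-6-methyl-1,4-dioxaspiro[4.5]dec-7-en-6-yl]pent-1-en-3-ol (carbinol epimers) | C=C(C)C(O)CC[C@@]1(C)C=CCCC12OCCO2 | intermediate
12 | 2-methyl-5-[(6S)-6-methyl-1,4-dioxaspiro[4.5]dec-7-en-6-yl]pent-1-en-3-one | C=C(C)C(=O)CC[C@@]1(C)C=CCCC12OCCO2 | intermediate
13 | triethylsilyl enol ether of the isopropyl ketone | CC(C)=C(O[Si](CC)(CC)CC)CC[C@@]1(C)C=CCCC12OCCO2 | intermediate (not isolated)
14 | 2-bromo-2-methyl-5-[(6S)-6-methyl-1,4-dioxaspiro[4.5]dec-7-en-6-yl]pentan-3-one | CC(C)(Br)C(=O)CC[C@@]1(C)C=CCCC12OCCO2 | intermediate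
15 | cis-4,4,10-trimethyldecalin-3,9-dione 9-ethylene ketal (5β-H, 10β-CH3) | CC1(C)C(=O)CC[C@@]2(C)[C@@H]1CCCC23OCCO3 | intermediate
16 | 3α-hydroxy-4,4,10-trimethyl-cis-decalin-9-one ethylene ketal | CC1(C)[C@H](O)CC[C@@]2(C)[C@@H]1CCCC23OCCO3 | intermediate (not isolated)
17 | 3α-hydroxy-4,4,10-trimethyl-cis-decalin-9-one | CC1(C)[C@H](O)CC[C@@]2(C)[C@@H]1CCCC2=O | intermediate
18 | 3α-(tert-butyldimethylsilyloxy)-4,4,10-trimethyl-cis-decalin-9-one | CC1(C)[C@H](O[Si](C)(C)C(C)(C)C)CC[C@@]2(C)[C@@H]1CCCC2=O | intermediate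
19 | methyltriphenylphosphonium bromide | C[P+](c1ccccc1)(c1ccccc1)c1ccccc1.[Br-] | starting material
20 | 3α-(tert-butyldimethylsilyloxy)-4,4,10-trimethyl-9-methylene-cis-decalin | CC1(C)[C@H](O[Si](C)(C)C(C)(C)C)CC[C@@]2(C)[C@@H]1CCCC2=C | intermediate
21 | 3α-(tert-butyldimethylsilyloxy)-4,4,10-trimethyl-9-methylene-cis-decalin-8-ol (C8 epimers) | CC1(C)[C@H](O[Si](C)(C)C(C)(C)C)CC[C@@]2(C)[C@@H]1CCC(O)C2=C | intermediate (not isolated)
22 | 3α-(tert-butyldimethylsilyloxy)-4,4,10-trimethyl-9-methylene-cis-decalin-8-one | CC1(C)[C@H](O[Si](C)(C)C(C)(C)C)CC[C@@]2(C)[C@@H]1CCC(=O)C2=C | intermediate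
23 | methyllithium | [Li]C | starting material
24 | 3α-(tert-butyldimethylsilyloxy)-4,4,8β,10-tetramethyl-9-methylene-cis-decalin-8α-ol | CC1(C)[C@H](O[Si](C)(C)C(C)(C)C)CC[C@@]2(C)[C@@H]1CC[C@@](C)(O)C2=C | intermediate
25 | 9-iodo-9-(phenylsulfonylmethyl) adduct of 24 (C9 epimers) | CC1(C)[C@H](O[Si](C)(C)C(C)(C)C)CC[C@@]2(C)[C@@H]1CC[C@@](C)(O)C2(I)CS(=O)(=O)c1ccccc1 | intermediate (not isolated)
26 | 3α-(tert-butyldimethylsilyloxy)-4,4,8β,10-tetramethyl-9-(phenylsulfonylmethylene)-cis-decalin-8α-ol (alkene geometry open) | CC1(C)[C@H](O[Si](C)(C)C(C)(C)C)CC[C@@]2(C)[C@@H]1CC[C@@](C)(O)C2=CS(=O)(=O)c1ccccc1 | intermediate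
27 | 3α-(tert-butyldimethylsilyloxy)-4,4,8β,10-tetramethyl-9β-(phenylsulfonylmethyl)-cis-decalin-8α-ol (9α-H) | CC1(C)[C@H](O[Si](C)(C)C(C)(C)C)CC[C@@]2(C)[C@@H]1CC[C@@](C)(O)[C@@H]2CS(=O)(=O)c1ccccc1 | intermediate
28 | (2E,6E)-farnesol | CC(C)=CCC/C(C)=C/CC/C(C)=C/CO | starting material
29 | (2E,6E)-farnesyl acetate | CC(C)=CCC/C(C)=C/CC/C(C)=C/COC(C)=O | intermediate
30 | (2E,6E,10E)-12-hydroxy-3,7,11-trimethyldodeca-2,6,10-trienyl acetate | OC/C(C)=C/CC/C(C)=C/CC/C(C)=C/COC(C)=O | intermediate
31 | (2E,6E,10E)-12-(tert-butyldimethylsilyloxy)-3,7,11-trimethyldodeca-2,6,10-trienyl acetate | CC(C)(C)[Si](C)(C)OC/C(C)=C/CC/C(C)=C/CC/C(C)=C/COC(C)=O | intermediate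
32 | (2E,6E,10E)-12-(tert-butyldimethylsilyloxy)-3,7,11-trimethyldodeca-2,6,10-trien-1-ol | CC(C)(C)[Si](C)(C)OC/C(C)=C/CC/C(C)=C/CC/C(C)=C/CO | intermediate
33 | (2E,6E,10E)-12-(tert-butyldimethylsilyloxy)-3,7,11-trimethyldodeca-2,6,10-trienyl methanesulfonate | CC(C)(C)[Si](C)(C)OC/C(C)=C/CC/C(C)=C/CC/C(C)=C/COS(C)(=O)=O | intermediate (not isolated)
34 | tert-butyl{[(2E,6E,10E)-12-bromo-2,6,10-trimethyldodeca-2,6,10-trienyl]oxy}dimethylsilane | CC(C)(C)[Si](C)(C)OC/C(C)=C/CC/C(C)=C/CC/C(C)=C/CBr | intermediate
35 | 3-O,26-O-bis(tert-butyldimethylsilyl)-11-(phenylsulfonyl) coupling product (C11 epimers) | CC1(C)[C@H](O[Si](C)(C)C(C)(C)C)CC[C@@]2(C)[C@@H]1CC[C@@](C)(O)[C@@H]2C(S(=O)(=O)c1ccccc1)C/C=C(C)/CC/C=C(C)/CC/C=C(C)/CO[Si](C)(C)C(C)(C)C | intermediate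
36 | (13E,17E,21E)-3α,26-bis(tert-butyldimethylsilyloxy)-5β-polypoda-13,17,21-trien-8α-ol | CC1(C)[C@H](O[Si](C)(C)C(C)(C)C)CC[C@@]2(C)[C@@H]1CC[C@@](C)(O)[C@@H]2CC/C=C(C)/CC/C=C(C)/CC/C=C(C)/CO[Si](C)(C)C(C)(C)C | intermediate
37 | (13E,17E,21E)-5β-polypoda-13,17,21-triene-3α,8α,26-triol | CC1(C)[C@H](O)CC[C@@]2(C)[C@@H]1CC[C@@](C)(O)[C@@H]2CC/C=C(C)/CC/C=C(C)/CC/C=C(C)/CO | intermediate
38 | (13E,17E,21E)-8α-hydroxy-3-oxo-5β-polypoda-13,17,21-trien-26-al | CC1(C)C(=O)CC[C@@]2(C)[C@@H]1CC[C@@](C)(O)[C@@H]2CC/C=C(C)/CC/C=C(C)/CC/C=C(C)/C=O | intermediate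
39 | Myrrhanone B | C/C(=C\CC/C(C)=C/CC[C@@H]1[C@@]2(C)CCC(=O)C(C)(C)[C@H]2CC[C@@]1(C)O)CC/C=C(\C)C(=O)O | target

**Step count**
Total: 27 steps. Longest linear sequence: 22 steps (steps 1–17 and 23–27); the side chain takes 5 steps (18–22).

**Steps most likely to fail**

Step 10. The hindered tertiary radical may take hydrogen from the tin hydride before it adds to the congested alkene carbon next to the quaternary centre, or the bromide may lose HBr. The fallback sets out from 14 and replaces the hydride chain by a xanthate group-transfer chain, in which no hydride is present and the radical is regenerated until it cyclises. Compound 14 with KSC(S)OEt in acetone should give the tertiary S-alkyl O-ethyl dithiocarbonate F1. Dilauroyl peroxide in refluxing 1,2-dichloroethane should then give the cyclised cis-decalin carrying the xanthate at C6, F2. Reduction of F2 with Bu3SnH and AIBN in toluene at 80 °C removes the xanthate and comes back to the route at 15.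

Step 15. Methyl delivery to C8 may show poor or reversed facial selectivity if ring B reacts through the other chair.

Step 17. Hydrogen delivery to the crowded, electron-poor trisubstituted alkene may be slow, or may occur without direction from the hydroxyl. The fallback sets out from 26 and delivers the C9 hydrogen as hydride from the C8 oxygen. LiAlH4 in THF at 0 °C should form the aluminate on O8, which transfers hydride to C9 (the β-carbon of the vinyl sulfone) through a five-membered transition state on the α face. Protonation of the α-sulfonyl carbanion on work-up comes back to the route at 27 directly; no new compound arises (F0).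

**Further compounds**
F1 | step 10 | S-[2-methyl-5-((6S)-6-methyl-1,4-dioxaspiro[4.5]dec-7-en-6-yl)-3-oxopentan-2-yl] O-ethyl dithiocarbonate | CCOC(=S)SC(C)(C)C(=O)CC[C@@]1(C)C=CCCC12OCCO2
F2 | step 10 | cis-4,4,10-trimethyldecalin-3,9-dione 9-ethylene ketal 6-(O-ethyl dithiocarbonate) (C6 epimers) | CC1(C)C(=O)CC[C@@]2(C)[C@@H]1C(SC(=S)OCC)CCC23OCCO3
F0 | step 17 | none | none
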